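The flavanone is cut at C2–C1′: a rhodium-catalysed asymmetric 1,4-addition of a chromenylboronic acid to a 7-O-MOM-8-prenylchromone sets the (2S) centre. Everything rests on the 2,2-dimethyl-2H-pyran ring fused to ring B: its C4–C4a and O1–C2 bonds are made in one operation from a phenol and 3-methylbut-2-enal. The key step exploits the phenol oxygen and the only free ortho carbon of 4-bromo-2-prenylphenol: boron-templated ortho attack on the aldehyde carbon leads to an ortho-quinone methide, whose oxa-6π electrocyclisation closes the pyran. The precursor is therefore an open-chain pair, a simple phenol and a C5 enal, with no pyran ring.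

Key step: step 2

Assumption: the (S)-configured biaryl bisphosphine (S)-MeO-F12-BIPHEP, (S)-6,6′-dimethoxy-2,2′-bis[bis(3,4,5-trifluorophenyl)phosphino]-1,1′-biphenyl, is taken to select the same enantioface of the chromone as of cyclohex-2-enone, which corresponds to (2S). If a model addition showed the opposite sense, the (R)-ligand would be used with nothing else changed.

Step 1
Reactants: 1 4-bromophenol; 2 prenyl bromide (1-bromo-3-methylbut-2-ene)
Product: 3 4-bromo-2-(3-methylbut-2-en-1-yl)phenol
Conditions: NaH (1.0 equiv), toluene, 0 °C; then 2, 0 °C to rt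
Reagents that add atoms: none
Why: ortho-C-alkylation of a sodium phenoxide in a non-polar solvent, where the aggregated ion pair shields oxygen and steers the primary allylic bromide to the ortho carbon in an SN2 manner, the para position being blocked by bromine; no stereocentre is formed.

Step 2
Reactants: 3 4-bromo-2-(3-methylbut-2-en-1-yl)phenol; 4 3-methylbut-2-enal
Product: 7 6-bromo-2,2-dimethyl-8-(3-methylbut-2-en-1-yl)-2H-chromene, via benzodioxaborin 5 (not isolated), via ortho-quinone methide 6 (not isolated)
Conditions: PhB(OH)2 (1.1 equiv), EtCO2H (0.3 equiv), toluene, reflux, Dean–Stark trap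
Reagents that add atoms: none
Why: Phenol 3, PhB(OH)2 and the aldehyde condense with loss of water so that boron holds the phenoxide and the aldehyde together and the single free ortho carbon attacks the aldehyde carbon through a six-membered transition state, which forms the aryl–C4 bond and gives benzodioxaborin 5. At reflux 5 fragments in a retro-hetero-Diels–Alder sense, extruding boron as triphenylboroxine and leaving ortho-quinone methide 6, a (Z)-1-oxatriene. Thermal disrotatory oxa-6π electrocyclisation of 6 then forms the O1–C2 bond, closes the six-membered pyran ring (electrocyclic closure of a 1-oxahexatriene, 6-endo in outcome) and restores the aromaticity of ring B. The closest known reaction type is the phenylboronic-acid-mediated condensation of phenols with α,β-unsaturated aldehydes to 2H-chromenes, a formal [3+3] annulation. No stereocentre results, since C2 carries two methyl groups and the racemic centre of 5 is destroyed in 6. The step needs attack through ring carbon (not oxygen) at the aldehyde carbon (not the β-carbon) and a single ortho site: the boron template secures the first two, the para bromine and the ortho prenyl group of 3 leave only one position open, and the weak carboxylic acid is not expected to cyclise the prenyl phenol.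

Step 3
Reactants: 7 6-bromo-2,2-dimethyl-8-(3-methylbut-2-en-1-yl)-2H-chromene
Product: 8 [2,2-dimethyl-8-(3-methylbut-2-en-1-yl)-2H-chromen-6-yl]boronic acid
Conditions: n-BuLi, THF, −78 °C; B(OiPr)3, −78 °C to rt; HCl (1 M aq.)
Reagents that add atoms: triisopropyl borate CC(C)OB(OC(C)C)OC(C)C; water O
Why: bromine–lithium exchange followed by borylation with a trialkyl borate and hydrolysis; at −78 °C the exchange is faster than allylic or benzylic deprotonation, and the aryllithium is trapped as the borate, which acid hydrolysis turns into the boronic acid.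

Step 4
Reactants: 9 2,4-dihydroxyacetophenone; 2 prenyl bromide
Product: 10 1-[2,4-dihydroxy-3-(3-methylbut-2-en-1-yl)phenyl]ethan-1-one
Conditions: KOH (10 % aq.), 0 °C to rt
Reagents that add atoms: none
Why: phenoxide C-alkylation (C-prenylation) in water, where hydrogen bonding to the phenoxide oxygens favours attack through carbon and C3, ortho to both oxygens, is the most nucleophilic ring carbon; site selectivity is expected to be modest, so 10 is separated from O- and C5-alkylated material by chromatography.

Step 5
Reactants: 10 1-[2,4-dihydroxy-3-(3-methylbut-2-en-1-yl)phenyl]ethan-1-one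
Product: 11 1-[2-hydroxy-4-(methoxymethoxy)-3-(3-methylbut-2-en-1-yl)phenyl]ethan-1-one
Conditions: MOMCl, K2CO3, acetone, rt
Reagents that add atoms: chloromethyl methyl ether COCCl
Why: Williamson-type O-alkylation in which the 2-OH, locked in a hydrogen bond to the acetyl carbonyl, is much less nucleophilic, so that only the 4-OH should be converted into the MOM acetal.

Step 6
Reactants: 11 1-[2-hydroxy-4-(methoxymethoxy)-3-(3-methylbut-2-en-1-yl)phenyl]ethan-1-one
Product: 13 7-(methoxymethoxy)-8-(3-methylbut-2-en-1-yl)-4H-chromen-4-one, via enaminone 12 (not isolated)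
Conditions: Me2NCH(OMe)2, toluene, 95 °C; then AcOH, 60 °C
Reagents that add atoms: N,N-dimethylformamide dimethyl acetal COC(OC)N(C)C
Why: condensation of the methyl ketone with the amide acetal gives enaminone 12, and mild acid then triggers intramolecular oxa-Michael addition of the phenol (6-endo-trig) and elimination of dimethylamine to the chromone; acetic acid is too weak to cleave the aryl MOM acetal or to cyclise the prenyl group.

Step 7
Reactants: 13 7-(methoxymethoxy)-8-(3-methylbut-2-en-1-yl)-4H-chromen-4-one; 8 [2,2-dimethyl-8-(3-methylbut-2-en-1-yl)-2H-chromen-6-yl]boronic acid (2.5 equiv)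
Product: 14 (2S)-2-[2,2-dimethyl-8-(3-methylbut-2-en-1-yl)-2H-chromen-6-yl]-7-(methoxymethoxy)-8-(3-methylbut-2-en-1-yl)-2,3-dihydro-4H-chromen-4-one
Conditions: [Rh(OH)(cod)]2 (1.5 mol %), (S)-MeO-F12-BIPHEP (3.3 mol %), toluene/H2O 10:1, 40 °C
Reagents that add atoms: none
Why: Hayashi–Miyaura asymmetric 1,4-addition, in which transmetalation gives an aryl complex of monovalent rhodium, the chromone C2=C3 bond inserts with the aryl group delivered to C2 on the enantioface selected by the C2-symmetric (S)-bisphosphine, and water protonates the rhodium enolate; the new C2 stereocentre is thus set (S) by ligand control, and the electron-poor ligand should accelerate insertion into the electron-rich chromone.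

Step 8
Reactants: 14 (2S)-2-[2,2-dimethyl-8-(3-methylbut-2-en-1-yl)-2H-chromen-6-yl]-7-(methoxymethoxy)-8-(3-methylbut-2-en-1-yl)-2,3-dihydro-4H-chromen-4-one
Product: 15 (2S)-2-[2,2-dimethyl-8-(3-methylbut-2-en-1-yl)-2H-chromen-6-yl]-7-hydroxy-8-(3-methylbut-2-en-1-yl)-2,3-dihydro-4H-chromen-4-one
Conditions: HCl (3 M aq.), MeOH, 40 °C
Reagents that add atoms: none
Why: acid-catalysed acetal solvolysis (MOM cleavage) with methanol as the formaldehyde acceptor; under dilute acid at mild temperature the two prenyl groups, the chromene and the C2 stereocentre, which could only be lost through ring opening, should persist.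

Compound list
1 | 4-bromophenol | Oc1ccc(Br)cc1 | starting material
2 | prenyl bromide (1-bromo-3-methylbut-2-ene) | CC(C)=CCBr | starting material
3 | 4-bromo-2-(3-methylbut-2-en-1-yl)phenol | CC(C)=CCc1cc(Br)ccc1O | intermediate
4 | 3-methylbut-2-enal | CC(C)=CC=O | starting material
5 | 6-bromo-4-(2-methylprop-1-en-1-yl)-8-(3-methylbut-2-en-1-yl)-2-phenyl-4H-1,3,2-benzodioxaborinine (racemic, not isolated) | CC(C)=CCc1cc(Br)cc2c1OB(c1ccccc1)OC2C=C(C)C | intermediate
6 | (6Z)-4-bromo-2-(3-methylbut-2-en-1-yl)-6-(3-methylbut-2-en-1-ylidene)cyclohexa-2,4-dien-1-one (ortho-quinone methide, not isolated) | O=C1C(CC=C(C)C)=CC(Br)=C/C1=C/C=C(C)C | intermediate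
7 | 6-bromo-2,2-dimethyl-8-(3-methylbut-2-en-1-yl)-2H-chromene | CC(C)=CCc1cc(Br)cc2c1OC(C)(C)C=C2 | intermediate
8 | [2,2-dimethyl-8-(3-methylbut-2-en-1-yl)-2H-chromen-6-yl]boronic acid | CC(C)=CCc1cc(B(O)O)cc2c1OC(C)(C)C=C2 | intermediate
9 | 2,4-dihydroxyacetophenone | CC(=O)c1ccc(O)cc1O | starting material
10 | 1-[2,4-dihydroxy-3-(3-methylbut-2-en-1-yl)phenyl]ethan-1-one | CC(=O)c1ccc(O)c(CC=C(C)C)c1O | intermediate
11 | 1-[2-hydroxy-4-(methoxymethoxy)-3-(3-methylbut-2-en-1-yl)phenyl]ethan-1-one | CC(=O)c1ccc(OCOC)c(CC=C(C)C)c1O | intermediate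
12 | (2E)-3-(dimethylamino)-1-[2-hydroxy-4-(methoxymethoxy)-3-(3-methylbut-2-en-1-yl)phenyl]prop-2-en-1-one (enaminone, not isolated) | CN(C)/C=C/C(=O)c1ccc(OCOC)c(CC=C(C)C)c1O | intermediate
13 | 7-(methoxymethoxy)-8-(3-methylbut-2-en-1-yl)-4H-chromen-4-one | COCOc1ccc2c(=O)ccoc2c1CC=C(C)C | intermediate
14 | (2S)-2-[2,2-dimethyl-8-(3-methylbut-2-en-1-yl)-2H-chromen-6-yl]-7-(methoxymethoxy)-8-(3-methylbut-2-en-1-yl)-2,3-dihydro-4H-chromen-4-one | CC(C)=CCc1cc([C@@H]2CC(=O)c3ccc(OCOC)c(CC=C(C)C)c3O2)cc2c1OC(C)(C)C=C2 | intermediate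
15 | (2S)-2-[2,2-dimethyl-8-(3-methylbut-2-en-1-yl)-2H-chromen-6-yl]-7-hydroxy-8-(3-methylbut-2-en-1-yl)-2,3-dihydro-4H-chromen-4-one | CC(C)=CCc1cc([C@@H]2CC(=O)c3ccc(O)c(CC=C(C)C)c3O2)cc2c1OC(C)(C)C=C2 | target

Total step count: 8. Longest linear sequence: 5 steps (steps 1, 2, 3, 7, 8, or equally steps 4, 5, 6, 7, 8).

Steps most likely to fail

Step 2 (key step). The para bromine lowers the nucleophilicity of the ortho carbon, so the boron-templated ortho-hydroxyalkylation may be slow; self-condensation of the enal and acid-induced closure of the prenyl group onto the phenol oxygen could then compete. The fallback sets out from 3 and comes back at 7 by an ether-first approach. Phenol 3 would be O-alkylated with 3-chloro-3-methylbut-1-yne (K2CO3, KI, acetone, reflux) to 4-bromo-1-[(2-methylbut-3-yn-2-yl)oxy]-2-(3-methylbut-2-en-1-yl)benzene F1. Heating F1 in N,N-diethylaniline at about 180 °C should trigger the aryl propargyl ether Claisen rearrangement, 1,5-hydrogen shift and oxa-6π electrocyclisation to chromene 7.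

Step 7. Insertion into the electron-rich 7-alkoxychromone may be slow relative to protodeboronation of the boronic acid, enantioface discrimination may be insufficient, and retro-oxa-Michael ring opening of the product may occur in the aqueous medium. The fallback sets out from 7 and 11 and comes back at 14 by a chalcone route with resolution.
- Bromide 7 would be lithiated and formylated (n-BuLi, THF, −78 °C; DMF; aq. HCl) to 2,2-dimethyl-8-(3-methylbut-2-en-1-yl)-2H-chromene-6-carbaldehyde F2.
- Claisen–Schmidt condensation of F2 with ketone 11 (KOH, EtOH, rt) should give (2E)-3-[2,2-dimethyl-8-(3-methylbut-2-en-1-yl)-2H-chromen-6-yl]-1-[2-hydroxy-4-(methoxymethoxy)-3-(3-methylbut-2-en-1-yl)phenyl]prop-2-en-1-one F3.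
- Intramolecular oxa-Michael addition (NaOAc, EtOH, reflux) should close F3 to racemic 2-[2,2-dimethyl-8-(3-methylbut-2-en-1-yl)-2H-chromen-6-yl]-7-(methoxymethoxy)-8-(3-methylbut-2-en-1-yl)-2,3-dihydro-4H-chromen-4-one F4.
- Preparative HPLC of F4 on a cellulose tris(3,5-dimethylphenylcarbamate) phase would deliver the (2S)-enantiomer 14.

Step 4. Site selectivity may be poor, because O-alkylation, alkylation at C5 and double alkylation compete with attack at C3. The fallback sets out from 9 and comes back at 10 by an ether/rearrangement approach.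
- Ketone 9 would be etherified at the non-chelated 4-OH with 3-chloro-3-methylbut-1-yne (K2CO3, KI, acetone, reflux) to 1-{2-hydroxy-4-[(2-methylbut-3-yn-2-yl)oxy]phenyl}ethan-1-one F5.
- Semihydrogenation (H2, Pd/CaCO3 poisoned with Pb(OAc)2, quinoline, EtOAc) should give 1-{2-hydroxy-4-[(2-methylbut-3-en-2-yl)oxy]phenyl}ethan-1-one F6.
- Aromatic Claisen rearrangement of F6 (N,N-diethylaniline, 140 °C) should transfer the allyl unit with allylic inversion to C3, the position flanked by both oxygens, giving 10.

Further compounds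
F1 | step 2 | 4-bromo-1-[(2-methylbut-3-yn-2-yl)oxy]-2-(3-methylbut-2-en-1-yl)benzene | CC(C)=CCc1cc(Br)ccc1OC(C)(C)C#C
F2 | step 7 | 2,2-dimethyl-8-(3-methylbut-2-en-1-yl)-2H-chromene-6-carbaldehyde | CC(C)=CCc1cc(C=O)cc2c1OC(C)(C)C=C2
F3 | step 7 | (2E)-3-[2,2-dimethyl-8-(3-methylbut-2-en-1-yl)-2H-chromen-6-yl]-1-[2-hydroxy-4-(methoxymethoxy)-3-(3-methylbut-2-en-1-yl)phenyl]prop-2-en-1-one | CC(C)=CCc1cc(/C=C/C(=O)c3ccc(OCOC)c(CC=C(C)C)c3O)cc2c1OC(C)(C)C=C2
F4 | step 7 | racemic 2-[2,2-dimethyl-8-(3-methylbut-2-en-1-yl)-2H-chromen-6-yl]-7-(methoxymethoxy)-8-(3-methylbut-2-en-1-yl)-2,3-dihydro-4H-chromen-4-one | CC(C)=CCc1cc(C2CC(=O)c3ccc(OCOC)c(CC=C(C)C)c3O2)cc2c1OC(C)(C)C=C2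
F5 | step 4 | 1-{2-hydroxy-4-[(2-methylbut-3-yn-2-yl)oxy]phenyl}ethan-1-one | CC(=O)c1ccc(OC(C)(C)C#C)cc1O
F6 | step 4 | 1-{2-hydroxy-4-[(2-methylbut-3-en-2-yl)oxy]phenyl}ethan-1-one | CC(=O)c1ccc(OC(C)(C)C=C)cc1O
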